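The numbers in the tables were computed with constants of no real substance.

A leftover of 17% of the starting material stands in the ochre run at 6.00 min, beside 34% of target. What is neither reads 51.0% at 0.500 min and 49.0% at 6.00 min. That pool, intermediate and isomer of the product together, stays nearly constant in ochre within the scatter, so the reckoning made here freezes [intermediate] in proportion to the starting charge. The asked flask is the blue run carried on.

in all of them: free catalyst 17 µM (in portions, 2); second catalyst 1.8 µM

| run | starting material | coupling partner | remark | time |
|---|---|---|---|---|
| blue | 1 mM | 1 mM | the very flask that is asked about, followed so far; portions every 3.0 s |  |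
| ochre | 0.67 mM | 1 mM | run made earlier; portions every 3.0 s |  |
| flask | 1.0 mM | 1.00 mM | the portions of free catalyst follow each other after 3.0 s, the first at the start | 6.0 min |

blue run (percent of the starting material charged)

| time / s | starting material / % | target / % |
|---|---|---|
| 10.0 | 37 | 12 |
| 12.0 | 33 | 18 |
| 15.0 | 31 | 20 |
| 25.0 | 24 | 26 |
| 30.0 | 19 | 24 |

ochre run (percent of the starting material charged)

| time / min | starting material / % | target / % |
|---|---|---|
| 0.500 | 26 | 23 |
| 1.50 | 21 | 32 |
| 3.00 | 20 | 31 |
| 4.00 | 20 | 33 |
| 6.00 | 17 | 34 |

(standard deviation of a reading: 2 percentage points)

- the state of affairs at 6.0 min: stopped, and by what, or still going (forward and back rates have come level / no working catalyst is left / it is still moving / all of the starting material has reacted / the coupling partner has run out first)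
- share of the starting material used up at 6.0 min
- target at 6.0 min, in percent of the starting material charged
- amount of target if the flask were left three thousand times as long, in percent of the starting material charged

- steps thought possible: coupling partner -> decomposed reagent; target <-> isomer of the product; coupling partner + second catalyst + intermediate -> second catalyst + target; starting material + free catalyst <-> free catalyst + intermediate; free catalyst -> spent catalyst
- the reaction counts as stopped when no species that holds the starting material changes by six tenths of a point or more over the second half of the time

Blue forms target at 0.0120 mM s⁻¹ over its first 10.0 s, then at 0.00600 mM s⁻¹ up to 30.0 s, a slowing by a factor of 2.00. Ochre goes from 0.00514 mM s⁻¹ over its first 0.500 min to 4.96 × 10⁻⁵ mM s⁻¹ after 1.50 min, a factor of about 103, though that late drift lies within the scatter.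

The reckoning reads this slowing as the coupling partner leaving by two exits, coupling with the intermediate and decomposing. Both rates are first order in it, so [coupling partner] cancels from their ratio:

odds = rate of coupling / rate of decomposition, proportional to [intermediate] at the same [second catalyst]

share of the coupling partner reaching target = odds / (1 + odds)

The mean of ochre's last 3 target readings gives a share of 21.9%. That makes 0.418 mM⁻¹ the coupling odds per mM of starting material charged. Blue then has odds of 0.418, a share of 29.5% and target of 29.5%. The reckoning expects the coupling partner to be the limiting reagent, and the same target at the longer time.

The forecast differs in cause, naming no working catalyst is left: “That residue is therefore left by catalyst death”. It gives 82% used up and target 33% at the asked time, 3.5 percentage points more target than the reckoning, and target 34% at the longer time.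

The flask gives: the coupling partner has run out first, with 78.5% used up, target 28.3% at 6.0 min and 28.3% at the long time.

    coupling partner → decomposed reagent (k = 0.0610 s⁻¹)
    target ⇌ isomer of the product (K = 0.100, k = 0.0770 s⁻¹)
    coupling partner + second catalyst + intermediate → second catalyst + target (k = 4.40 × 10⁷ M⁻² s⁻¹)
    starting material + free catalyst ⇌ free catalyst + intermediate (K = 2.20, k = 9600 M⁻¹ s⁻¹)
    free catalyst → spent catalyst (k = 8.50 × 10⁻⁵ s⁻¹)

At 6.00 min the flask holds coupling partner at 0% of its charge and free catalyst at 97.0%, and the reckoned 29.5% stands 1.2 points above the target found. The neighbour charged with 2.5 mM of starting material, its other charges as in the flask, takes the same coupling odds per mM: odds of 1.05, a share of 51.1%, and target of 20.4% of its starting material. That neighbour gives 18.3% of target, with coupling partner at 0% and intermediate at 54.9%.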